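Slowness in the later part of Wednesday's run is the clue here: the substrate falls quickly at first, then drags.

| setting | Wednesday's | Saturday's | dawn | spring |
|---|---|---|---|---|
| substrate | 0.20 M | 0.20 M | 0.20 M | 0.20 M |
| partner A | 0.24 M | 0.24 M | 0.240 M | 0.240 M |
| partner B | 0.42 M | 0.66 M | 0.300 M | 0.300 M |
| temperature | 30 °C | 48 °C | 35 °C | 60 °C |
| remark | run made earlier | run made earlier |  |  |
| time |  |  | 4.0 h | 4.0 h |

Wednesday's run (percent of the substrate charged)

| time / h | substrate / % | target / % | open intermediate / % |
|---|---|---|---|
| 0.167 | 88.3 | 0 | 11.0 |
| 0.500 | 75.1 | 2.0 | 19.0 |
| 0.833 | 64.9 | 4.9 | 20.7 |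
| 1.33 | 59.3 | 11.3 | 20.1 |
| 2.00 | 51.7 | 16.6 | 18.9 |
| 2.50 | 47.3 | 20.0 | 18.2 |

Saturday's run (percent of the substrate charged)

| time / min | substrate / % | target / % | open intermediate / % |
|---|---|---|---|
| 5.00 | 71.0 | 3.9 | 18.8 |
| 15.0 | 47.3 | 14.6 | 20.6 |
| 25.0 | 32.7 | 25.2 | 16.5 |
| 40.0 | 19.9 | 31.1 | 11.5 |
| 60.0 | 10.8 | 36.2 | 5.7 |
| 80.0 | 7.8 | 36.1 | 2.8 |

(scatter of a reading: 1 percentage point)

- which of these there is most of at the end, counted by the substrate in it, dawn (open intermediate / substrate / target)
- which of these there is most of at the end, counted by the substrate in it, spring (open intermediate / substrate / target)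
- the largest of these amounts at the end, in percent of the substrate charged, dawn
- the largest of these amounts at the end, in percent of the substrate charged, spring

- steps that have been proposed: substrate + partner B -> open intermediate; partner B + partner A -> second intermediate; open intermediate + second intermediate -> target; 2 second intermediate -> homo product; open intermediate -> decomposed reagent

Take the main step first, substrate + partner B → open intermediate. Its rate is k1·c(substrate)·c(partner B), so c(partner B) is the concentration that sets the pseudo-first-order rate of the substrate. Wednesday's first reading gives k1 of about 1.77 /M/h. With that constant, read at 30 °C, and c(partner B) held at the new charge of 0.300 M, the half-life is 1.30 h, shorter than the 4.0 h allowed, and 12.0% of the substrate would remain.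

Now add partner B + partner A → second intermediate. Between 1.33 h and 2.50 h Wednesday's substrate decays at only 0.193 /h, which with k1 means c(partner B) near 0.109 M around 2.00 h. So these readings put the partner B spent by then at about 0.311 M. The substrate's fall accounts for about 0.0966 M of it, and the rest goes to partner A, which reckons about 10.6% of partner A's charge as left.

Both steps are first order in partner B, so c(partner B) cancels between them. The selectivity factor s, the ln of the fraction of substrate left over the ln of the fraction of partner A left, equals k1/k2 at a given temperature, and here it reads 0.294. With this s, substrate and partner A move along one curve, and the position on it is set by the partner B spent. The new charge of 0.300 M is a little less than Wednesday's reckoned spending, so my own reckoning, with s held at Wednesday's reading although dawn stands at 35 °C and spring at 60 °C, ends the substrate a little above 51.7%.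

The remaining steps, open intermediate + second intermediate → target, 2 second intermediate → homo product and open intermediate → decomposed reagent, consume neither substrate nor partner B, so adding them does not change this reckoning of the substrate.

The forecast names substrate for dawn and substrate for spring, at 56% and 54%, the hotter flask “with the same selectivity”.

The flasks end with substrate largest in dawn at 62.0% and substrate largest in spring at 65.3%. The forecast named the right species and stands 6 percentage points and 11 points low.

    substrate + partner B → open intermediate (k = 8.30 × 10⁻⁴ /M/s, Ea = 59.0 kJ/mol)
    partner B + partner A → second intermediate (k = 0.00430 /M/s, Ea = 72.0 kJ/mol)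
    open intermediate + second intermediate → target (k = 0.00130 /M/s, Ea = 80.0 kJ/mol)
    2 second intermediate → homo product (k = 1.70 × 10⁻⁴ /M/s, Ea = 60.0 kJ/mol)
    open intermediate → decomposed reagent (k = 1.80 × 10⁻⁴ /s, Ea = 107 kJ/mol)
    (constants at 35 °C)

Read from the ends of the flasks, s is 0.193 in dawn and 0.132 in spring, lower in spring than in dawn, where Wednesday's run at 30 °C read 0.294. At the start of spring, partner B goes to partner A 9.1 times as fast as to substrate. In the neighbour of spring charged with 0.12 M of partner B, 56% of partner A remains, so spring's s reckons 92.6% of substrate, and that flask ends at 93%.

All runs stem from a simulated flask for an exercise; scatter was added.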